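**Retrosynthetic overview**
1. Target 10 ⇒ 8. The C15–O bond comes from a 1,3-transposition of the tertiary allylic alcohol (manool-type side chain), which also creates the 13E alkene.
2. 8 ⇒ 5. The exocyclic C8=C17 alkene comes from the equatorial 8α-OH, where an anti elimination can only use the C17 methyl hydrogens.
3. 5 ⇒ 3. The 19-CHO and 3-OAc come from the 3β,19-diol by primary-selective oxidation and then acetylation.
4. Key disconnections are C19–O (new, catalyst-controlled hydroxylation of the axial 4β-methyl, which creates the C4 stereocentre) and C3–O (known 3β C–H hydroxylation) ⇒ (−)-sclareol 1.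
5. No ring is formed and no C–C bond is made. Rings A and B, with C5, C9 and C10, are taken intact from 1.

Assumption: labdane numbering is used. Commercial (−)-sclareol is the (13R)-labd-14-ene-8α,13-diol of the normal series (10β-methyl, 5α-H, 9α-H), the same absolute series as the target, which is (3S,4R,5R,9S,10R,13E) with an axial 4β-CHO.

**Step 1**
Reactants: 1 (−)-sclareol
Product: 2 3β-hydroxysclareol
Conditions: P450 BM3 C3-hydroxylase variant (clarified E. coli lysate), NADP+ (cat.), phosphite dehydrogenase, Na2HPO3, air, K2HPO4/KH2PO4 buffer pH 8.0, 5% EtOH, 25 °C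
Reagents that add atoms: dioxygen, O=O
Why: Cytochrome P450 C–H hydroxylation (hydrogen abstraction, oxygen rebound) with BM3 variants evolved for sclareol and sclareolide is a known preparative reaction that attacks only the equatorial 3β-H and, because rebound retains configuration, sets C3 as 3S (3β-OH).

**Step 2**
Reactants: 2 3β-hydroxysclareol
Product: 3 3β,19-dihydroxysclareol (labd-14-ene-3β,8α,13,19-tetraol)
Conditions: new P450 variant (clarified lysate; chosen by screening for the 4S product), NADP+ (cat.), phosphite dehydrogenase, Na2HPO3, air, K2HPO4/KH2PO4 buffer pH 8.0, 5% DMSO, 25 °C, stopped at full conversion of 2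
Reagents that add atoms: dioxygen, O=O
Why: Proposed new method: a new P450 variant is built by adding a hydrogen-bond clamp (Asn/Gln side chains in the distal pocket) for the 3β-OH and by filling the space over C1/C20 with bulky residues, so that ring A docks with its β face flat on the heme; in this pose only the axial 4β-methyl (C19) points at the oxo ligand while the equatorial 4α-methyl (C18) lies in the ring plane and points away, so hydrogen abstraction by the tetravalent iron-oxo porphyrin radical cation and fast oxygen rebound form the C19–O bond and turn C4 into the stereocentre of the target; position in the pocket rather than bond strength decides the site, and the closest known reaction types are P450-variant hydroxylation of an unactivated methyl group of artemisinin and the plant P450 oxidation of the axial C19 methyl in labdane and kaurane biosynthesis.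

**Step 3**
Reactants: 3 3β,19-dihydroxysclareol
Product: 4 3β,8α,13-trihydroxylabd-14-en-19-al
Conditions: TEMPO (10 mol %), PhI(OAc)2 (1.1 equiv), CH2Cl2, 23 °C
Reagents that add atoms: none
Why: Oxoammonium (TEMPO) oxidation is sterically biased towards primary carbinols, so the 19-CH2OH goes to the aldehyde while the secondary 3β-OH, the two tertiary alcohols and the vinyl group stay untouched, and the aldehyde has no α-hydrogen, so C4 cannot epimerise.

**Step 4**
Reactants: 4 3β,8α,13-trihydroxylabd-14-en-19-al
Product: 5 3β-acetoxy-8α,13-dihydroxylabd-14-en-19-al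
Conditions: Ac2O (1.5 equiv), pyridine, DMAP (5 mol %), CH2Cl2, 0 °C
Reagents that add atoms: acetic anhydride, CC(=O)OC(C)=O
Why: DMAP-catalysed acylation at 0 °C esterifies only the secondary 3β-OH (the tertiary 8- and 13-OH groups are inert), with retention at C3 and under conditions too mild for a retro-aldol reaction.

**Step 5**
Reactants: 5 3β-acetoxy-8α,13-dihydroxylabd-14-en-19-al
Product: 8 3β-acetoxy-13-hydroxylabda-8(17),14-dien-19-al, via 13-O-trimethylsilyl ether 6 (not isolated), via 13-O-trimethylsilyl 8(17)-ene 7 (not isolated)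
Conditions: TMSOTf (1.05 equiv), 2,6-lutidine, CH2Cl2, −78 °C; then pyridine, SOCl2 (1.5 equiv), −78 to −30 °C; then citric acid, MeOH, 0 °C
Reagents that add atoms: none
Why: Transient silylation takes the open-chain 13-OH before the ring 8α-OH (which is flanked by C9 and the axial C17 methyl); the chlorosulfite of the equatorial 8α-OH then undergoes pyridine-mediated E2 elimination, for which only the C17 methyl hydrogens can become anti-periplanar, giving the exocyclic alkene, and mild acid methanolysis frees the 13-OH.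

**Step 6**
Reactants: 8 3β-acetoxy-13-hydroxylabda-8(17),14-dien-19-al
Product: 10 3β-acetoxy-15-hydroxylabda-8(17),13E-dien-19-al (target), via 15-O-trimethylsilyl ether 9 (not isolated)
Conditions: Ph3SiOReO3 (3 mol %), N,O-bis(trimethylsilyl)acetamide (1.3 equiv), Et2O, 0 °C; then citric acid, MeOH, 0 °C; AgNO3–SiO2 chromatography to remove the 13Z isomer
Reagents that add atoms: none
Why: Oxo-rhenium-catalysed 1,3-transposition of an allylic alcohol ([3,3] shift of the perrhenate ester) forms the C15–O bond; it is pulled forward by selective silylation of the primary alcohol, and the chair transition state with the larger C12 chain pseudo-equatorial favours the 13E alkene.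

**Compound list**
1 | (−)-sclareol, (13R)-labd-14-ene-8α,13-diol | C[C@@]1(O)CC[C@H]2C(C)(C)CCC[C@]2(C)[C@H]1CC[C@](C)(C=C)O | starting material
2 | 3β-hydroxysclareol (labd-14-ene-3β,8α,13-triol) | C[C@@]1(O)CC[C@H]2C(C)(C)[C@@H](O)CC[C@]2(C)[C@H]1CC[C@](C)(C=C)O | intermediate
3 | 3β,19-dihydroxysclareol (axial 4β-CH2OH) | C[C@@]1(O)CC[C@H]2[C@@](C)(CO)[C@@H](O)CC[C@]2(C)[C@H]1CC[C@](C)(C=C)O | intermediate
4 | 3β,8α,13-trihydroxylabd-14-en-19-al | C[C@@]1(O)CC[C@H]2[C@@](C)(C=O)[C@@H](O)CC[C@]2(C)[C@H]1CC[C@](C)(C=C)O | intermediate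
5 | 3β-acetoxy-8α,13-dihydroxylabd-14-en-19-al | C[C@@]1(O)CC[C@H]2[C@@](C)(C=O)[C@@H](OC(C)=O)CC[C@]2(C)[C@H]1CC[C@](C)(C=C)O | intermediate
6 | 13-O-trimethylsilyl ether of 5 | C[C@@]1(O)CC[C@H]2[C@@](C)(C=O)[C@@H](OC(C)=O)CC[C@]2(C)[C@H]1CC[C@](C)(C=C)O[Si](C)(C)C | intermediate
7 | 3β-acetoxy-13-trimethylsilyloxylabda-8(17),14-dien-19-al | C=C1CC[C@H]2[C@@](C)(C=O)[C@@H](OC(C)=O)CC[C@]2(C)[C@H]1CC[C@](C)(C=C)O[Si](C)(C)C | intermediate
8 | 3β-acetoxy-13-hydroxylabda-8(17),14-dien-19-al (13R) | C=C1CC[C@H]2[C@@](C)(C=O)[C@@H](OC(C)=O)CC[C@]2(C)[C@H]1CC[C@](C)(C=C)O | intermediate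
9 | 3β-acetoxy-15-trimethylsilyloxylabda-8(17),13E-dien-19-al | C=C1CC[C@H]2[C@@](C)(C=O)[C@@H](OC(C)=O)CC[C@]2(C)[C@H]1CC/C(C)=C/CO[Si](C)(C)C | intermediate
10 | 3β-acetoxy-15-hydroxylabda-8(17),13E-dien-19-al, (3S,4R,5R,9S,10R) | C=C1CC[C@H]2[C@@](C)(C=O)[C@@H](OC(C)=O)CC[C@]2(C)[C@H]1CC/C(C)=C/CO | target

**Total step count:** 6. **Longest linear sequence:** 6.

**Steps most likely to fail**

Step 2 (the new step). The variants screened may all prefer C18, C2 or the 3-carbinol. The fallback sets out from 1 and comes back at 4, so steps 1 to 3 are not needed.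
- Compound 1 is fermented with wild-type Cunninghamella, which is known to give 19-hydroxysclareol F1 beside other hydroxy isomers. The yield is low and chromatography is needed.
- F1 is oxidised with TEMPO/PhI(OAc)2 to 8α,13-dihydroxylabd-14-en-19-al F2.
- F2 is condensed with 2-(aminomethyl)pyridine (TsOH cat., toluene, 80 °C) to the picolyl imine F3.
- F3 is submitted to the known copper/O2 imine-directed hydroxylation of a neighbouring methylene (Cu(OTf)2, sodium ascorbate, O2, acetone–MeOH, 50 °C).
- The axial C19 imine can reach only the gauche, equatorial 3β-H, because 5-H is anti and C18 offers only stronger primary C–H bonds. This gives the 3β-hydroxy imine F4.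
- The Na4EDTA work-up hydrolyses F4 to 4.

Step 5. The selectivity of the transient silylation may be low, and endocyclic alkenes may form. The fallback sets out from 5 and comes back at 10, so it replaces steps 5 and 6.
- AcCl/N,N-dimethylaniline gives 3β,8α,13-triacetoxylabd-14-en-19-al F5.
- The [3,3] allylic acetate shift catalysed by divalent palladium (PdCl2(MeCN)2, THF, 23 °C), long used on sclareol diacetate, gives 3β,8α,15-triacetoxylabd-13E-en-19-al F6.
- Thermal syn elimination of the tertiary acetate (2,4,6-collidine, reflux) gives 3β,15-diacetoxylabda-8(17),13E-dien-19-al F7.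
- K2CO3/MeOH at 0 °C cleaves only the primary allylic acetate and gives 10.

Step 6. The E/Z ratio may be modest, because the methyl group and the C12 chain differ little in size. The fallback sets out from 8 and comes back at 10, and it replaces the oxo-metal shift by ionic chemistry.
- PBr3 (Et2O, pyridine cat., −10 °C) converts the tertiary vinyl carbinol by SN2′ into 3β-acetoxy-15-bromolabda-8(17),13E-dien-19-al F8, as linalool gives geranyl bromide.
- HCO2Cs in DMF gives 3β-acetoxy-15-formyloxylabda-8(17),13E-dien-19-al F9.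
- NaHCO3/MeOH removes the formate much faster than the hindered 3-acetate and gives 10.

**Further compounds**
F1 | step 2 | 19-hydroxysclareol (labd-14-ene-8α,13,19-triol) | C[C@@]1(O)CC[C@H]2[C@@](C)(CO)CCC[C@]2(C)[C@H]1CC[C@](C)(C=C)O
F2 | step 2 | 8α,13-dihydroxylabd-14-en-19-al | C[C@@]1(O)CC[C@H]2[C@@](C)(C=O)CCC[C@]2(C)[C@H]1CC[C@](C)(C=C)O
F3 | step 2 | N-(pyridin-2-ylmethyl) E-imine of F2 | C[C@@]1(O)CC[C@H]2[C@@](C)(/C=N/Cc3ccccn3)CCC[C@]2(C)[C@H]1CC[C@](C)(C=C)O
F4 | step 2 | N-(pyridin-2-ylmethyl) E-imine of 4 (3β-hydroxy imine) | C[C@@]1(O)CC[C@H]2[C@@](C)(/C=N/Cc3ccccn3)[C@@H](O)CC[C@]2(C)[C@H]1CC[C@](C)(C=C)O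
F5 | step 5 | 3β,8α,13-triacetoxylabd-14-en-19-al | C[C@@]1(OC(C)=O)CC[C@H]2[C@@](C)(C=O)[C@@H](OC(C)=O)CC[C@]2(C)[C@H]1CC[C@](C)(C=C)OC(C)=O
F6 | step 5 | 3β,8α,15-triacetoxylabd-13E-en-19-al | C[C@@]1(OC(C)=O)CC[C@H]2[C@@](C)(C=O)[C@@H](OC(C)=O)CC[C@]2(C)[C@H]1CC/C(C)=C/COC(C)=O
F7 | step 5 | 3β,15-diacetoxylabda-8(17),13E-dien-19-al | C=C1CC[C@H]2[C@@](C)(C=O)[C@@H](OC(C)=O)CC[C@]2(C)[C@H]1CC/C(C)=C/COC(C)=O
F8 | step 6 | 3β-acetoxy-15-bromolabda-8(17),13E-dien-19-al | C=C1CC[C@H]2[C@@](C)(C=O)[C@@H](OC(C)=O)CC[C@]2(C)[C@H]1CC/C(C)=C/CBr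
F9 | step 6 | 3β-acetoxy-15-formyloxylabda-8(17),13E-dien-19-al | C=C1CC[C@H]2[C@@](C)(C=O)[C@@H](OC(C)=O)CC[C@]2(C)[C@H]1CC/C(C)=C/COC=O
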